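**Retrosynthetic overview**

Ring numbering used below: C1 = ketone carbon, C2 = carbon bearing CH2CO2Me, C3 = vinylic CH, C4 = carbinol carbon, C5 = carbon bearing the geranylgeranyl chain, C6 = ring CH2.
Target ⇒ acyclic (Z)-enol triflate aldehyde: the only ring, the cyclohexenone, is closed last through the C3–C4 bond by an intramolecular Nozaki–Hiyama–Kishi addition, which also creates the C4 stereocentre and releases the free γ-hydroxy enone with no protecting group left.
Enabling feature: the γ-hydroxy-enone array C1(=O)–C2=C3–C4(OH) of the six-membered ring, in which C3 is a vinylic CH held cis to the ketone across C2=C3 (an alkenylmetal site) and C4 is a secondary carbinol (an aldehyde site), the two being the ends of the chain C3–C2–C1–C6–C5–C4.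
Enol triflate aldehyde ⇒ silyl-protected methyl ketone: C3 by kinetic formylation of the methyl group, the CH2CO2Me arm by C-alkylation of the resulting 1,3-dicarbonyl with methyl bromoacetate, then O-triflation, desilylation and oxidation.
Methyl ketone ⇒ β-substituted γ-lactone (MeLi opening) ⇒ succinate imide + geranylgeranyl bromide (auxiliary-controlled alkylation sets C5).

Key step: step 12

Remark: commercial geranylgeraniol is taken to be the all-E isomer ("geranylgeranyl" below always means the (2E,6E,10E)-3,7,11,15-tetramethylhexadeca-2,6,10,14-tetraen-1-yl group), and the two 3-oxo aldehydes of steps 7 and 8 are drawn as their chelated (Z)-hydroxymethylene enols.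

**Route**

Step 1
Reactants: 1 geranylgeraniol
Product: 2 geranylgeranyl bromide
Conditions: PBr3 (0.4 equiv), Et2O, −10 °C
Reagents that add atoms: phosphorus tribromide, BrP(Br)Br
Why: SN2 displacement at the primary allylic carbon of the phosphite ester formed in situ should give the bromide at low temperature without allylic transposition or loss of alkene geometry (alcohol-to-bromide conversion with PBr3).

Step 2
Reactants: 3 (R)-4-benzyl-1,3-oxazolidin-2-one; 4 methyl 4-chloro-4-oxobutanoate
Product: 5 methyl 4-[(4R)-4-benzyl-2-oxo-1,3-oxazolidin-3-yl]-4-oxobutanoate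
Conditions: n-BuLi, THF, −78 °C; then 4, −78 to 0 °C
Reagents that add atoms: none
Why: N-acylation of the lithiated oxazolidinone by the acid chloride (imide formation) is much faster than any attack on the methyl ester.

Step 3
Reactants: 5 methyl 4-[(4R)-4-benzyl-2-oxo-1,3-oxazolidin-3-yl]-4-oxobutanoate; 2 geranylgeranyl bromide
Product: 6 methyl (3R)-4-[(4R)-4-benzyl-2-oxo-1,3-oxazolidin-3-yl]-3-(geranylgeranyl)-4-oxobutanoate
Conditions: NaN(SiMe3)2, THF, −78 °C; then 2, −78 to −40 °C
Reagents that add atoms: none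
Why: Evans asymmetric alkylation, in which the chelated (Z)-sodium enolate of the imide (the imide α-CH2 is more acidic than the ester α-CH2) is alkylated at the primary carbon of the allylic bromide on the face opposite the benzyl group, which sets C5 as R.

Step 4
Reactants: 6 methyl (3R)-4-[(4R)-4-benzyl-2-oxo-1,3-oxazolidin-3-yl]-3-(geranylgeranyl)-4-oxobutanoate
Product: 8 (4R)-4-(geranylgeranyl)oxolan-2-one, via hydroxy ester 7 (not isolated)
Conditions: NaBH4, THF/H2O, 0 °C to rt; then PPTS (cat.), toluene, 40 °C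
Reagents that add atoms: none
Why: Chemoselective borohydride reduction of the exocyclic imide carbonyl (reductive removal of the auxiliary) spares the methyl ester and the alkenes, and the γ-hydroxy ester then closes to the γ-lactone by intramolecular transesterification without touching the stereocentre.

Step 5
Reactants: 8 (4R)-4-(geranylgeranyl)oxolan-2-one
Product: 9 (4R)-4-(geranylgeranyl)-5-hydroxypentan-2-one
Conditions: MeLi (1.05 equiv), THF, −78 °C; AcOH quench at −78 °C
Reagents that add atoms: methyllithium, [Li]C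
Why: Mono-addition of an organolithium to a lactone, where the lithium lactolate is stable at −78 °C and opens to the γ-hydroxy methyl ketone only on protonation, so a second addition should not occur.

Step 6
Reactants: 9 (4R)-4-(geranylgeranyl)-5-hydroxypentan-2-one
Product: 10 (4R)-5-[(tert-butyldimethylsilyl)oxy]-4-(geranylgeranyl)pentan-2-one
Conditions: TBSCl, imidazole, CH2Cl2, 0 °C to rt
Reagents that add atoms: tert-butyldimethylsilyl chloride, CC(C)(C)[Si](C)(C)Cl
Why: Silyl ether protection of the primary alcohol, which also draws the hydroxy ketone out of its lactol equilibrium.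

Step 7
Reactants: 10 (4R)-5-[(tert-butyldimethylsilyl)oxy]-4-(geranylgeranyl)pentan-2-one
Product: 11 (5R)-6-[(tert-butyldimethylsilyl)oxy]-5-(geranylgeranyl)-3-oxohexanal, drawn as its (1Z)-1-hydroxyhex-1-en-3-one enol
Conditions: LiN(iPr)2 (1.1 equiv), THF, −78 °C; then CF3CH2OCHO, −78 °C; AcOH work-up
Reagents that add atoms: 2,2,2-trifluoroethyl formate, O=COCC(F)(F)F
Why: Kinetic deprotonation occurs at the methyl group and not at the β-branched methylene, and the lithium enolate is C-formylated by the activated formate (crossed Claisen condensation), the product being held as its chelated enolate until work-up.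

Step 8
Reactants: 11 (5R)-6-[(tert-butyldimethylsilyl)oxy]-5-(geranylgeranyl)-3-oxohexanal; 12 methyl bromoacetate
Product: 13 methyl (3Z,6R)-7-[(tert-butyldimethylsilyl)oxy]-6-(geranylgeranyl)-3-(hydroxymethylidene)-4-oxoheptanoate (enol of the 3-formyl-4-oxo ester)
Conditions: NaH (1.0 equiv), THF, 0 °C; then 12 (1.05 equiv), 0 °C to rt
Reagents that add atoms: none
Why: SN2 C-alkylation of the chelated sodium enolate of the 1,3-dicarbonyl unit by the soft α-bromo ester places the CH2CO2Me group on C2, the only carbon flanked by both carbonyls.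

Step 9
Reactants: 13 methyl (3Z,6R)-7-[(tert-butyldimethylsilyl)oxy]-6-(geranylgeranyl)-3-(hydroxymethylidene)-4-oxoheptanoate
Product: 14 methyl (3Z,6R)-7-[(tert-butyldimethylsilyl)oxy]-6-(geranylgeranyl)-4-oxo-3-{[(trifluoromethanesulfonyl)oxy]methylidene}heptanoate
Conditions: LiN(SiMe3)2 (1.0 equiv), THF, −78 °C; then N-(5-chloro-2-pyridyl)bis(trifluoromethanesulfonimide), −78 to 0 °C
Reagents that add atoms: N-(5-chloro-2-pyridyl)bis(trifluoromethanesulfonimide), Clc1ccc(nc1)N(S(=O)(=O)C(F)(F)F)S(=O)(=O)C(F)(F)F
Why: Enolate O-triflation at the less hindered, aldehyde-derived oxygen of the lithium-chelated 1,3-dicarbonyl enolate should give the enol triflate with the triflyloxy group cis to the ketone (Z), the geometry that the ring closure needs.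

Step 10
Reactants: 14 methyl (3Z,6R)-7-[(tert-butyldimethylsilyl)oxy]-6-(geranylgeranyl)-4-oxo-3-{[(trifluoromethanesulfonyl)oxy]methylidene}heptanoate
Product: 15 methyl (3Z,6R)-6-(geranylgeranyl)-7-hydroxy-4-oxo-3-{[(trifluoromethanesulfonyl)oxy]methylidene}heptanoate
Conditions: HF (48% aq.), MeCN, 0 °C
Reagents that add atoms: none
Why: Acidic desilylation of the primary silyl ether without amine or basic fluoride, conditions under which the enol triflate, the ester and the trisubstituted alkenes should persist.

Step 11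
Reactants: 15 methyl (3Z,6R)-6-(geranylgeranyl)-7-hydroxy-4-oxo-3-{[(trifluoromethanesulfonyl)oxy]methylidene}heptanoate
Product: 16 methyl (3Z,6R)-6-(geranylgeranyl)-4,7-dioxo-3-{[(trifluoromethanesulfonyl)oxy]methylidene}heptanoate
Conditions: Dess–Martin periodinane, CH2Cl2, 0 °C to rt; crude aldehyde used at once
Reagents that add atoms: none
Why: Dess–Martin oxidation converts the primary alcohol into the aldehyde under neutral, non-enolising conditions, so the adjacent C5 stereocentre should not epimerise.

Step 12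
Reactants: 16 methyl (3Z,6R)-6-(geranylgeranyl)-4,7-dioxo-3-{[(trifluoromethanesulfonyl)oxy]methylidene}heptanoate
Product: 18 methyl 2-[(3R,4R)-4-(geranylgeranyl)-3-hydroxy-6-oxocyclohex-1-en-1-yl]acetate (target), via alkenylchromium dichloride 17 (not isolated)
Conditions: CrCl2 (6 equiv), NiCl2 (2 mol %), degassed DMF, rt, 0.005 M (slow addition of 16); then H2O
Reagents that add atoms: none
Why: Zerovalent nickel (formed from NiCl2 and CrCl2) inserts into the activated C3–OTf bond, the alkenyl group passes to trivalent chromium to give 17, and the C3–Cr bond adds to the tethered aldehyde through a chromium-bridged four-centre transition state, the carbinol being released on aqueous work-up. The closest known reaction type is the intramolecular Nozaki–Hiyama–Kishi coupling of alkenyl triflates or iodides with aldehydes, which forms carbocycles with retention of alkene geometry. The six-membered ring closes in a 6-exo-trig mode (C3 attacks the exocyclic C4=O), and only the (Z)-triflate, with C3 cis to the acyl chain on C2=C3, can reach the aldehyde. The new C4 stereocentre is controlled by C5: with the geranylgeranyl group pseudoequatorial and anti to the incoming C3, the chromium-bound oxygen has to lie syn-periplanar to the C3–Cr bond and therefore pseudoaxial, which should give the cis (4R,5R) carbinol. The step needs chemoselectivity for the aldehyde over the ketone and the ester, secured by the low carbonyl reactivity of organochromium reagents and by the fact that those carbonyls could only be reached through three- or four-membered rings, and it must neither epimerise C5 nor dehydrate the product, which the neutral, non-basic medium should secure. Any (E)-triflate carried along should stay inert or be drawn in by E/Z equilibration of the β-acyl alkenylnickel species.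

**Compound list**

1 | geranylgeraniol, (2E,6E,10E)-3,7,11,15-tetramethylhexadeca-2,6,10,14-tetraen-1-ol | OC/C=C(\C)CC/C=C(\C)CC/C=C(\C)CCC=C(C)C | starting material
2 | geranylgeranyl bromide, (2E,6E,10E)-1-bromo-3,7,11,15-tetramethylhexadeca-2,6,10,14-tetraene | BrC/C=C(\C)CC/C=C(\C)CC/C=C(\C)CCC=C(C)C | intermediate
3 | (R)-4-benzyl-1,3-oxazolidin-2-one | O=C1N[C@H](Cc2ccccc2)CO1 | starting material
4 | methyl 4-chloro-4-oxobutanoate | COC(=O)CCC(Cl)=O | starting material
5 | methyl 4-[(4R)-4-benzyl-2-oxo-1,3-oxazolidin-3-yl]-4-oxobutanoate | COC(=O)CCC(=O)N1[C@H](Cc2ccccc2)COC1=O | intermediate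
6 | methyl (3R)-4-[(4R)-4-benzyl-2-oxo-1,3-oxazolidin-3-yl]-3-(geranylgeranyl)-4-oxobutanoate | COC(=O)C[C@@H](C/C=C(\C)CC/C=C(\C)CC/C=C(\C)CCC=C(C)C)C(=O)N1[C@H](Cc2ccccc2)COC1=O | intermediate
7 | methyl (3R)-3-(geranylgeranyl)-4-hydroxybutanoate (hydroxy ester, not isolated) | COC(=O)C[C@@H](C/C=C(\C)CC/C=C(\C)CC/C=C(\C)CCC=C(C)C)CO | intermediate
8 | (4R)-4-(geranylgeranyl)oxolan-2-one | O=C1C[C@@H](C/C=C(\C)CC/C=C(\C)CC/C=C(\C)CCC=C(C)C)CO1 | intermediate
9 | (4R)-4-(geranylgeranyl)-5-hydroxypentan-2-one | CC(=O)C[C@@H](C/C=C(\C)CC/C=C(\C)CC/C=C(\C)CCC=C(C)C)CO | intermediate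
10 | (4R)-5-[(tert-butyldimethylsilyl)oxy]-4-(geranylgeranyl)pentan-2-one | CC(=O)C[C@@H](C/C=C(\C)CC/C=C(\C)CC/C=C(\C)CCC=C(C)C)CO[Si](C)(C)C(C)(C)C | intermediate
11 | (5R)-6-[(tert-butyldimethylsilyl)oxy]-5-(geranylgeranyl)-3-oxohexanal, as its (1Z)-hydroxymethylene enol | O/C=C\C(=O)C[C@@H](C/C=C(\C)CC/C=C(\C)CC/C=C(\C)CCC=C(C)C)CO[Si](C)(C)C(C)(C)C | intermediate
12 | methyl bromoacetate | COC(=O)CBr | starting material
13 | methyl (3Z,6R)-7-[(tert-butyldimethylsilyl)oxy]-6-(geranylgeranyl)-3-(hydroxymethylidene)-4-oxoheptanoate | COC(=O)C/C(=C/O)C(=O)C[C@@H](C/C=C(\C)CC/C=C(\C)CC/C=C(\C)CCC=C(C)C)CO[Si](C)(C)C(C)(C)C | intermediate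
14 | methyl (3Z,6R)-7-[(tert-butyldimethylsilyl)oxy]-6-(geranylgeranyl)-4-oxo-3-{[(trifluoromethanesulfonyl)oxy]methylidene}heptanoate | COC(=O)C/C(=C/OS(=O)(=O)C(F)(F)F)C(=O)C[C@@H](C/C=C(\C)CC/C=C(\C)CC/C=C(\C)CCC=C(C)C)CO[Si](C)(C)C(C)(C)C | intermediate
15 | methyl (3Z,6R)-6-(geranylgeranyl)-7-hydroxy-4-oxo-3-{[(trifluoromethanesulfonyl)oxy]methylidene}heptanoate | COC(=O)C/C(=C/OS(=O)(=O)C(F)(F)F)C(=O)C[C@@H](C/C=C(\C)CC/C=C(\C)CC/C=C(\C)CCC=C(C)C)CO | intermediate
16 | methyl (3Z,6R)-6-(geranylgeranyl)-4,7-dioxo-3-{[(trifluoromethanesulfonyl)oxy]methylidene}heptanoate | COC(=O)C/C(=C/OS(=O)(=O)C(F)(F)F)C(=O)C[C@@H](C/C=C(\C)CC/C=C(\C)CC/C=C(\C)CCC=C(C)C)C=O | intermediate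
17 | methyl (3Z,6R)-3-[(dichlorochromio)methylidene]-6-(geranylgeranyl)-4,7-dioxoheptanoate (alkenylchromium dichloride, trivalent chromium, not isolated) | COC(=O)C/C(=C/[Cr](Cl)Cl)C(=O)C[C@@H](C/C=C(\C)CC/C=C(\C)CC/C=C(\C)CCC=C(C)C)C=O | intermediate
18 | methyl 2-[(3R,4R)-4-(geranylgeranyl)-3-hydroxy-6-oxocyclohex-1-en-1-yl]acetate | COC(=O)CC1=C[C@H](O)[C@H](C/C=C(\C)CC/C=C(\C)CC/C=C(\C)CCC=C(C)C)CC1=O | target

**Step count and risks**

Total step count: 12.
Longest linear sequence: 11 steps (steps 2 to 12, from 3 and 4 to 18); step 1 is a one-step side branch that joins at step 3.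

Steps most likely to fail:

Step 12. The facial selectivity of the addition to the aldehyde may be low or reversed if the chain at C5 turns pseudoaxial in a competing transition state, so that the trans carbinol dominates. The fallback sets out from 16 and corrects C4 afterwards by a stereospecific substitution instead of relying on substrate control. The same ring closure is run and the trans carbinol, methyl 2-[(3S,4R)-4-(geranylgeranyl)-3-hydroxy-6-oxocyclohex-1-en-1-yl]acetate F1, is taken on. Mitsunobu inversion (4-nitrobenzoic acid, PPh3, DIAD, toluene, 0 °C) should give the cis ester, methyl 2-[(3R,4R)-4-(geranylgeranyl)-3-(4-nitrobenzoyloxy)-6-oxocyclohex-1-en-1-yl]acetate F2. Brief methanolysis (K2CO3 cat., MeOH, 0 °C, in which exchange at the methyl ester is degenerate) should then release the carbinol, and the fallback comes back to the route at 18.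

Step 8. The ambident enolate may be alkylated on oxygen, or C2 may be alkylated twice. The fallback sets out from 10 and makes the C2–CH2 bond by cross-coupling at an sp2 carbon instead of enolate alkylation. Condensation with Me2NCH(OMe)2 (neat, 80 °C) at the methyl group should give the enaminone (1E,5R)-6-[(tert-butyldimethylsilyl)oxy]-1-(dimethylamino)-5-(geranylgeranyl)hex-1-en-3-one F3. Iodination (I2, Et3N, CH2Cl2, 0 °C) should give the α-iodo enaminone (1Z,5R)-6-[(tert-butyldimethylsilyl)oxy]-1-(dimethylamino)-5-(geranylgeranyl)-2-iodohex-1-en-3-one F4. Negishi coupling with the Reformatsky reagent BrZnCH2CO2Me (Pd(PPh3)4, THF, 40 °C) should give methyl (3E,6R)-7-[(tert-butyldimethylsilyl)oxy]-3-[(dimethylamino)methylidene]-6-(geranylgeranyl)-4-oxoheptanoate F5. Mild hydrolysis of the enaminone (AcOH/THF/H2O, rt) comes back to the route at 13.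

Step 9. O-Sulfonylation of the stabilised enolate may be slow, may occur on the ketone-derived oxygen, or may lose geometric control.

**Further compounds**

F1 | step 12 | methyl 2-[(3S,4R)-4-(geranylgeranyl)-3-hydroxy-6-oxocyclohex-1-en-1-yl]acetate | COC(=O)CC1=C[C@@H](O)[C@H](C/C=C(\C)CC/C=C(\C)CC/C=C(\C)CCC=C(C)C)CC1=O
F2 | step 12 | methyl 2-[(3R,4R)-4-(geranylgeranyl)-3-(4-nitrobenzoyloxy)-6-oxocyclohex-1-en-1-yl]acetate | COC(=O)CC1=C[C@H](OC(=O)c2ccc(cc2)[N+](=O)[O-])[C@H](C/C=C(\C)CC/C=C(\C)CC/C=C(\C)CCC=C(C)C)CC1=O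
F3 | step 8 | (1E,5R)-6-[(tert-butyldimethylsilyl)oxy]-1-(dimethylamino)-5-(geranylgeranyl)hex-1-en-3-one | CN(C)/C=C/C(=O)C[C@@H](C/C=C(\C)CC/C=C(\C)CC/C=C(\C)CCC=C(C)C)CO[Si](C)(C)C(C)(C)C
F4 | step 8 | (1Z,5R)-6-[(tert-butyldimethylsilyl)oxy]-1-(dimethylamino)-5-(geranylgeranyl)-2-iodohex-1-en-3-one | CN(C)/C=C(\I)C(=O)C[C@@H](C/C=C(\C)CC/C=C(\C)CC/C=C(\C)CCC=C(C)C)CO[Si](C)(C)C(C)(C)C
F5 | step 8 | methyl (3E,6R)-7-[(tert-butyldimethylsilyl)oxy]-3-[(dimethylamino)methylidene]-6-(geranylgeranyl)-4-oxoheptanoate | COC(=O)C/C(=C\N(C)C)C(=O)C[C@@H](C/C=C(\C)CC/C=C(\C)CC/C=C(\C)CCC=C(C)C)CO[Si](C)(C)C(C)(C)C
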